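**Retrosynthetic overview**

- Feature: C1, the quaternary oxirane carbon bearing an oxygen and the C7 benzoyloxymethyl arm, lies para to C4 and is flanked by the arms C2–C3 and C6–C5. The cyclohexene ring therefore maps onto the carbinol carbon and the two enantiotopic enone arms of an achiral 4-substituted p-quinol.
- Disconnections: oxirane C6–O1 (O1 displaces a 6α-sulfonate) ⇒ O2 benzoate ⇒ O1/O2 acetal; C6–O ⇒ epoxidation/Wharton transposition of the remaining enone arm; C2–O2 ⇒ acetalization/oxa-Michael on the p-quinol; p-quinol ⇒ phenol.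
- C3: oxygenation α to the ketone is expected anti to the dioxolane, which would give the 3-epimer. C3 is therefore taken to an enone and reduced, so that hydride (not oxygen) enters anti to the acetal and O3 ends cis to O2.
- Ring order: carbocycle by dearomatization of the arene (step 2), temporary dioxolane (step 3), oxirane (step 14).

Key step: step 3

Convention: ring atoms are numbered as in the target (C1 quaternary carbon bearing C7, C2 benzoate carbinol, C3 free carbinol, C4=C5, C6 oxirane CH); β is the face of O1/O2 and of the final oxirane oxygen, α is the face of C7. The target is read as (1S,2R,3R,6S), with the oxirane oxygen, O2 and O3 all β.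

Assumption: the sense of induction of the chiral phosphoric acid on this quinol cannot be predicted with certainty, so the catalyst antipode that delivers 7 is fixed in a pilot run (both antipodes are commercial).

**Route**

Step 1
Reactants: 1 4-hydroxybenzyl alcohol; 2 benzoic acid
Product: 3 4-hydroxybenzyl benzoate
Conditions: PPh3, DIAD, THF, 0 °C → rt
Reagents that add atoms: benzoic acid (2), O=C(O)c1ccccc1
Why: Mitsunobu esterification is chemoselective for the benzylic hydroxyl of a phenolic alcohol because the betaine is protonated by the carboxylic acid (pKa about 4) and not by the phenol (pKa about 10), so benzoate displaces the activated benzylic oxygen and the phenol stays free; no stereocenter is involved.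

Step 2
Reactants: 3 4-hydroxybenzyl benzoate
Product: 4 4-(benzoyloxymethyl)-4-hydroxycyclohexa-2,5-dien-1-one
Conditions: PhI(OAc)2, MeCN–H2O (3:1), 0 °C
Reagents that add atoms: water, O
Why: Iodine(III) oxidative dearomatization of a para-substituted phenol, in which water is captured at the substituted para carbon to give the achiral p-quinol while the benzoate is inert to the oxidant.

Step 3
Reactants: 4 p-quinol; 5 isobutyraldehyde
Product: 7 dioxolane enone (O1/O2 cis-fused on the β face), via quinol hemiacetal 6 (not isolated)
Conditions: i-PrCHO (3 equiv), TRIP-type BINOL phosphoric acid (10 mol %), CH2Cl2, rt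
Reagents that add atoms: isobutyraldehyde (5), CC(C)C=O
Why: The phosphoric acid catalyses reversible addition of the tertiary hydroxyl of 4 to the aldehyde and then, acting as a bifunctional acid/base, delivers the hemiacetal hydroxyl of 6 to the β-carbon (C2) of one enone arm; this acetalization–oxa-Michael cascade is the known Brønsted-acid desymmetrization of p-quinols and p-peroxyquinols with aliphatic aldehydes. The dioxolane closes 5-exo-trig, so O1 and O2 are necessarily cis, and C1 becomes stereogenic only because one of its two enantiotopic arms is consumed. Which arm reacts, and with it the absolute configuration of C1 and C2 together, is decided by the hydrogen-bonded chiral pocket of the catalyst. The acetal carbon is set by dynamic kinetic resolution of the rapidly epimerizing hemiacetal, the isopropyl group ending exo. The step needs only enantiotopic-group selectivity: 4 has a single hydroxyl able to form a hemiacetal, the primary oxygen is capped as the benzoate, and the second enone arm cannot react because the dioxolane can form only once.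

Step 4
Reactants: 7 dioxolane enone
Product: 8 4-silyloxy-3,5-diene (silyl dienol ether of 7)
Conditions: TBSOTf, Et3N, CH2Cl2, −78 → 0 °C
Reagents that add atoms: tert-butyldimethylsilyl triflate, CC(C)(C)[Si](C)(C)OS(=O)(=O)C(F)(F)F
Why: Soft enolization of the enone can only go toward C3, since the γ-carbon C1 is quaternary, and it avoids a free metal enolate that could expel O2 by retro-oxa-Michael; no stereocenter is touched.

Step 5
Reactants: 8 silyl dienol ether
Product: 10 3α-silyloxy enone, via silyloxy oxirane 9 (not isolated)
Conditions: mCPBA, NaHCO3, CH2Cl2, −20 → 0 °C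
Reagents that add atoms: mCPBA, O=C(OO)c1cccc(Cl)c1
Why: Rubottom oxidation, in which the peracid epoxidizes the electron-rich enol-ether bond C3=C4 in preference to C5=C6 and the silyloxy oxirane opens with 1,4-silyl shift to the α-silyloxy ketone; attack is expected on the α face, anti to the dioxolane, placing O3 trans to O2, but this center is provisional and is reset in steps 10 and 11, so its ratio is immaterial.

Step 6
Reactants: 10 3α-silyloxy enone
Product: 11 5α,6α-epoxy ketone
Conditions: t-BuOOH (decane), DBU, CH2Cl2, 0 °C
Reagents that add atoms: tert-butyl hydroperoxide, CC(C)(C)OO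
Why: Weitz–Scheffer nucleophilic epoxidation, in which the peroxide anion should add to C6 axially and anti to the pseudoaxial C1–O1 bond of the half-chair that keeps CH2OBz and OTBS equatorial, that is on the α face, so that C5 and C6 are set trans to O1; the weakly basic peroxide should not enolize C3 at 0 °C and the benzoate tolerates the anhydrous medium.

Step 7
Reactants: 11 epoxy ketone
Product: 14 6α-allylic alcohol, via epoxy hydrazone 12 (not isolated), via alkenyl diazene 13 (not isolated)
Conditions: N2H4·H2O, AcOH, MeOH, 0 °C → rt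
Reagents that add atoms: none
Why: Wharton transposition, in which the hydrazone opens the oxirane at C5 to the alkenyl diazene and loss of N2 leaves C4=C5; the C6–O bond is never broken, so the α-oxirane becomes the 6α-hydroxyl trans to O1, and buffered hydrazine at or below room temperature should spare the benzoate and the silyl ether.

Step 8
Reactants: 14 6α-allylic alcohol
Product: 15 6α-mesylate
Conditions: Ms2O, Et3N, DMAP (cat.), CH2Cl2, −20 → 0 °C
Reagents that add atoms: methanesulfonic anhydride, CS(=O)(=O)OS(C)(=O)=O
Why: O-sulfonylation of the only free hydroxyl with retention at C6; the anhydride keeps chloride out (no SN2' path), and the mesylate is neopentyl-like and flanked by electron-withdrawing oxygens, which disfavours both SN2 and ionization.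

Step 9
Reactants: 15 6α-mesylate
Product: 16 3α-alcohol
Conditions: HF·pyridine, pyridine, THF, 0 °C → rt
Reagents that add atoms: none
Why: Fluoride desilylation under buffered, weakly acidic conditions that should leave the acetal, the benzoate and the mesylate intact.

Step 10
Reactants: 16 3α-alcohol
Product: 17 4-en-3-one
Conditions: Dess–Martin periodinane, NaHCO3, CH2Cl2, 0 °C → rt
Reagents that add atoms: none
Why: Dess–Martin oxidation of the allylic alcohol erases the provisional C3 center under non-basic conditions, so C2 should not epimerize and O1 should not be β-eliminated.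

Step 11
Reactants: 17 4-en-3-one
Product: 18 3β-alcohol
Conditions: NaBH4, CeCl3·7H2O, MeOH, −78 °C
Reagents that add atoms: none
Why: Luche 1,2-reduction, in which hydride is delivered to C3 from the α face, anti to the cis-fused dioxolane whose pseudoaxial O1 screens the β face, as is general for cyclohexenones flanked by a cis-fused acetal; the new hydroxyl is therefore β and cis to O2, and at −78 °C the cerium-activated carbonyl should react before the mesylate is displaced.

Step 12
Reactants: 18 3β-alcohol
Product: 19 3β-silyl ether
Conditions: TBSOTf, 2,6-lutidine, CH2Cl2, −78 → −20 °C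
Reagents that add atoms: tert-butyldimethylsilyl triflate, CC(C)(C)[Si](C)(C)OS(=O)(=O)C(F)(F)F
Why: O-silylation with a silyl triflate and a hindered pyridine generates no alkoxide, so the 3β-oxygen cannot displace the 6α-mesylate across the ring, and it marks O3 so that O2 can later be acylated alone.

Step 13
Reactants: 19 3β-silyl ether
Product: 20 1β,2β-diol
Conditions: HS(CH2)3SH, BF3·OEt2 (cat.), CH2Cl2, −30 → 0 °C
Reagents that add atoms: none
Why: Lewis-acid-promoted transthioacetalization, in which the oxocarbenium ion formed at the acetal carbon is trapped irreversibly by the dithiol; only the acetal C–O bonds are cleaved, so C1 and C2 keep their configuration, and at low temperature the secondary silyl ether, the benzoate and the deactivated mesylate should survive.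

Step 14
Reactants: 20 1β,2β-diol
Product: 21 1β,6β-oxirane
Conditions: DBU, toluene, rt
Reagents that add atoms: none
Why: Intramolecular Williamson closure (3-exo-tet) in which the tertiary O1, trans-diaxial to the 6α-mesylate in the reactive half-chair, attacks C6 with inversion; the oxirane therefore lies on the β face, cis to O2 and O3, and the amidine base is too weak to build up free alkoxides that would shuttle the C7 benzoate or the C3 silyl group.

Step 15
Reactants: 21 1β,6β-oxirane; 22 benzoyl chloride
Product: 23 2-O-benzoyl-3-O-silyl epoxide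
Conditions: BzCl, pyridine, DMAP (cat.), CH2Cl2, 0 °C → rt
Reagents that add atoms: benzoyl chloride (22), O=C(Cl)c1ccccc1
Why: DMAP-catalysed acylation of O2, the only free hydroxyl, with retention at C2.

Step 16
Reactants: 23 2-O-benzoyl-3-O-silyl epoxide
Product: 24 target
Conditions: HF·pyridine, pyridine, THF, 0 °C
Reagents that add atoms: none
Why: Buffered fluoride desilylation is non-basic, so the benzoyl group should not migrate from O2 to the cis O3, and the oxirane, flanked by acyloxy-bearing carbons, should not be opened.

**Compound list**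

1 | 4-hydroxybenzyl alcohol | OCc1ccc(O)cc1 | starting material
2 | benzoic acid | O=C(O)c1ccccc1 | starting material
3 | 4-hydroxybenzyl benzoate | O=C(OCc1ccc(O)cc1)c1ccccc1 | intermediate
4 | 4-(benzoyloxymethyl)-4-hydroxycyclohexa-2,5-dien-1-one (achiral p-quinol) | O=C1C=CC(O)(COC(=O)c2ccccc2)C=C1 | intermediate
5 | isobutyraldehyde | CC(C)C=O | starting material
6 | hemiacetal of 4 with isobutyraldehyde at the tertiary oxygen (both epimers, interconverting; not isolated) | O=C1C=CC(OC(O)C(C)C)(COC(=O)c2ccccc2)C=C1 | intermediate
7 | 1-(benzoyloxymethyl)-1β,2β-(isobutylidenedioxy)cyclohex-5-en-4-one; cis-fused dioxolane, isopropyl exo, C7 α | O=C1C[C@H]2O[C@H](C(C)C)O[C@@]2(COC(=O)c3ccccc3)C=C1 | intermediate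
8 | 4-(tert-butyldimethylsilyloxy)cyclohexa-3,5-diene derived from 7 (silyl dienol ether) | CC(C)(C)[Si](C)(C)OC1=C[C@H]2O[C@H](C(C)C)O[C@@]2(COC(=O)c3ccccc3)C=C1 | intermediate
9 | 3α,4α-epoxy-4β-silyloxy-cyclohex-5-ene from 8 (not isolated) | CC(C)(C)[Si](C)(C)O[C@]12C=C[C@]3(COC(=O)c4ccccc4)O[C@@H](C(C)C)O[C@@H]3[C@H]1O2 | intermediate
10 | 3α-(tert-butyldimethylsilyloxy) derivative of enone 7 (O3 trans to O2; expected major epimer) | O=C1[C@H](O[Si](C)(C)C(C)(C)C)[C@H]2O[C@H](C(C)C)O[C@@]2(COC(=O)c3ccccc3)C=C1 | intermediate
11 | 5α,6α-epoxy-3α-silyloxy-4-ketone (oxirane trans to O1) | O=C1[C@H](O[Si](C)(C)C(C)(C)C)[C@H]2O[C@H](C(C)C)O[C@@]2(COC(=O)c3ccccc3)[C@@H]4O[C@H]14 | intermediate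
12 | hydrazone of epoxy ketone 11 (not isolated) | NN=C1[C@H](O[Si](C)(C)C(C)(C)C)[C@H]2O[C@H](C(C)C)O[C@@]2(COC(=O)c3ccccc3)[C@@H]4O[C@H]14 | intermediate
13 | 4-diazenyl-cyclohex-4-ene with 6α-hydroxyl and 3α-silyloxy (alkenyl diazene; not isolated) | N=NC1=C[C@@H](O)[C@]2(COC(=O)c3ccccc3)O[C@@H](C(C)C)O[C@@H]2[C@H]1O[Si](C)(C)C(C)(C)C | intermediate
14 | 1β,2β-isobutylidene acetal of the cyclohex-4-ene with 3α-OTBS and 6α-OH | CC(C)(C)[Si](C)(C)O[C@H]1C=C[C@@H](O)[C@]2(COC(=O)c3ccccc3)O[C@@H](C(C)C)O[C@H]12 | intermediate
15 | 6α-mesylate of 14 | CC(C)(C)[Si](C)(C)O[C@H]1C=C[C@@H](OS(C)(=O)=O)[C@]2(COC(=O)c3ccccc3)O[C@@H](C(C)C)O[C@H]12 | intermediate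
16 | 3α-hydroxy-6α-mesyloxy-cyclohex-4-ene acetal | O[C@H]1C=C[C@@H](OS(C)(=O)=O)[C@]2(COC(=O)c3ccccc3)O[C@@H](C(C)C)O[C@H]12 | intermediate
17 | 6α-mesyloxy-cyclohex-4-en-3-one acetal | O=C1C=C[C@@H](OS(C)(=O)=O)[C@]2(COC(=O)c3ccccc3)O[C@@H](C(C)C)O[C@H]12 | intermediate
18 | 3β-hydroxy-6α-mesyloxy-cyclohex-4-ene acetal (O3 cis to O2) | O[C@@H]1C=C[C@@H](OS(C)(=O)=O)[C@]2(COC(=O)c3ccccc3)O[C@@H](C(C)C)O[C@H]12 | intermediate
19 | 3β-(tert-butyldimethylsilyloxy)-6α-mesyloxy-cyclohex-4-ene acetal | CC(C)(C)[Si](C)(C)O[C@@H]1C=C[C@@H](OS(C)(=O)=O)[C@]2(COC(=O)c3ccccc3)O[C@@H](C(C)C)O[C@H]12 | intermediate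
20 | 1-(benzoyloxymethyl)-3β-silyloxy-6α-mesyloxy-cyclohex-4-ene-1β,2β-diol | CC(C)(C)[Si](C)(C)O[C@@H]1C=C[C@@H](OS(C)(=O)=O)[C@@](O)(COC(=O)c2ccccc2)[C@@H]1O | intermediate
21 | 1β,6β-epoxy-2β-hydroxy-3β-silyloxy-cyclohex-4-ene with C7 benzoate | O=C(OC[C@]12O[C@H]1C=C[C@@H](O[Si](C)(C)C(C)(C)C)[C@H]2O)c1ccccc1 | intermediate
22 | benzoyl chloride | O=C(Cl)c1ccccc1 | starting material
23 | 2-O-benzoyl-3-O-TBS derivative of the target | O=C(OC[C@]12O[C@H]1C=C[C@@H](O[Si](C)(C)C(C)(C)C)[C@H]2OC(=O)c1ccccc1)c1ccccc1 | intermediate
24 | [(1S,2R,3R,6S)-2-(benzoyloxy)-3-hydroxy-7-oxabicyclo[4.1.0]hept-4-en-1-yl]methyl benzoate | O=C(OC[C@]12O[C@H]1C=C[C@@H](O)[C@H]2OC(=O)c1ccccc1)c1ccccc1 | target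

**Step count and risks**

Total step count: 16. Longest linear sequence: 16 steps (1 → 24).

Steps most likely to fail:

1. Step 3 (key step). The phosphoric acid may discriminate the two enone arms poorly, or the hindered, inductively deactivated tertiary hydroxyl may form the hemiacetal too slowly. Fallback: change the tether from a hemiacetal to a boronate. Starting from 4, phenylboronic acid and a bifunctional cinchona-derived amine–thiourea (boronic acid hemiester oxa-Michael addition) should give the cis-fused cyclic phenylboronate F1. Exchange with pinacol releases the cis-1,2-diol F2, and acetalization with isobutyraldehyde dimethyl acetal and PPTS (thermodynamic exo-isopropyl acetal) returns to the route at 7.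

2. Step 6. The peroxide anion may attack the β face of C6, or the basic medium may reopen the dioxolane by retro-oxa-Michael. Fallback: bring in the C6 oxygen by cycloaddition. Starting from 7, KHMDS with Comins' reagent at −78 °C gives the dienyl triflate F3, and Pd(OAc)2/PPh3/Bu3N/HCO2H reduces it to the cyclohexa-3,5-diene acetal F4. Photooxygenation (O2, tetraphenylporphyrin, hν, −40 °C) adds singlet oxygen across C3/C6 on the α face, anti to the dioxolane as with acetonides of arene cis-dihydrodiols, to give the endoperoxide F5. Thiourea reduces it to the 3α,6α-diol F6, and TBSCl/imidazole silylates the less hindered C3 hydroxyl, rejoining the route at 14 and by-passing steps 4–7.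

3. Step 13. The Lewis-acidic exchange may strip the C3 silyl ether or ionize the allylic mesylate. Fallback: remove the acetal before any silyl group is present. Starting from 18, aqueous trifluoroacetic acid hydrolyses the acetal to the triol mesylate F7, and DBU closes the oxirane to the epoxy diol F8. TBSCl/imidazole then silylates the allylic O3–H in preference to O2–H, which is flanked by the quaternary oxirane carbon, rejoining the route at 21.

Further compounds
F1 | step 3 | cis-fused cyclic phenylboronate of 1-(benzoyloxymethyl)-1β,2β-dihydroxycyclohex-5-en-4-one | O=C1C[C@H]2OB(c3ccccc3)O[C@@]2(COC(=O)c4ccccc4)C=C1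
F2 | step 3 | 1-(benzoyloxymethyl)-1β,2β-dihydroxycyclohex-5-en-4-one | O=C1C[C@@H](O)[C@](O)(COC(=O)c2ccccc2)C=C1
F3 | step 6 | dienyl triflate of 7 (4-triflyloxy-cyclohexa-3,5-diene acetal) | O=S(=O)(OC1=C[C@H]2O[C@H](C(C)C)O[C@@]2(COC(=O)c3ccccc3)C=C1)C(F)(F)F
F4 | step 6 | 1-(benzoyloxymethyl)-1β,2β-(isobutylidenedioxy)cyclohexa-3,5-diene | C1=C[C@H]2O[C@H](C(C)C)O[C@@]2(COC(=O)c3ccccc3)C=C1
F5 | step 6 | 3α,6α-endoperoxide of F4 | C1=C[C@H]2OO[C@@H]1[C@H]3O[C@H](C(C)C)O[C@@]23COC(=O)c4ccccc4
F6 | step 6 | 3α,6α-dihydroxy-cyclohex-4-ene acetal | O[C@H]1C=C[C@@H](O)[C@]2(COC(=O)c3ccccc3)O[C@@H](C(C)C)O[C@H]12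
F7 | step 13 | 1-(benzoyloxymethyl)-6α-mesyloxy-cyclohex-4-ene-1β,2β,3β-triol | O[C@@H]1C=C[C@@H](OS(C)(=O)=O)[C@@](O)(COC(=O)c2ccccc2)[C@@H]1O
F8 | step 13 | 1β,6β-epoxy-2β,3β-dihydroxy-cyclohex-4-ene with C7 benzoate | O=C(OC[C@]12O[C@H]1C=C[C@@H](O)[C@H]2O)c1ccccc1
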